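## Structural features

The target 38 is a C20 gibberellin-type acid. Cyclohexane ring A is trans-fused along C5–C10 to cyclopentane ring B, ring B is cis-fused along C8–C9 to ring C, and rings C and D form a bicyclo[3.2.1]octane whose two-carbon bridge carries the exocyclic C16=C17 methylene. A six-membered lactone joins the C20 carboxyl on C10 to the oxygen on C12, which sits 1,3-diaxial to C10 on ring C. C7 (on C6) and C19 (on C4) are free acids, and ring A carries a cis 2,3-diol. There are ten stereocentres; C2, C3, C4, C5, C6, C8, C9 and C10 form one unbroken chain, three are quaternary (C4, C8, C10), and C19 and C20 are syn-axial on ring A. The fragile groups are the exocyclic alkene (no hydrogenolysis, no strong acid, no unselective electrophilic oxidant), C6 (alpha to a carboxyl and allylic in the open-chain precursors), the cis-diol (glycol cleavage), and the axial C19 carboxyl, which is hard to free from an ordinary ester and can trap a C20 hydroxyl as a lactone. The real difficulty is the crowded C4–C5–C10–C9 sequence with its trans A/B junction, which must be set relative to the distant bridgehead C8. The key step exploits two features: the C3 oxygen beside quaternary C4 (methyl plus carboxyl) is the mark of a 2-methyl-3-oxo ester radical at C4, and C9 is beta to the C12 oxygen, so C4–C5 and C9–C10 can form in one oxidative radical cascade across a C5=C10 alkene that ends on a ring C enone.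

## Logic of the disconnections

38 from 37: no skeletal bond is cut, only the two ester C–O bonds. The axial C19 ester is too hindered for hydroxide, which would also open the lactone and threaten C6. Both acids are therefore carried as 2-(trimethylsilyl)ethyl esters that fragment on attack of fluoride at silicon. The demand is that no other protecting group needing a different final operation remains in 37.

37 from 36 from 34: the C3–H and C2–O bonds are cut, taking the cis-diol back to a 3-ketone. In 34 the C3 carbonyl is the only enolizable ketone, so oxygenation at C2 needs no regiochemical choice. Both new centres must be read from the ring A chair: oxygen transfer to the beta face, then equatorial hydride delivery.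

34 from 31 from 30 from 29: the lactone acyl–oxygen bond is cut to a primary C20 alcohol and a 12-hydroxyl, and these go back to the silyl ether and the two ketones of 29. These are oxidation-level changes only. The forward demands are hydride attack on C12 anti to C10, an oxidant selective for the primary alcohol, and no build-up of a free C20 hydroxyl beside the C19 ester. C3 is reduced and re-oxidized on the way; this is accepted so that a choice between two enolizable ketones never arises.

29 from 28: C4–C5 and C9–C10 are cut, which opens rings A and B and removes four stereocentres (C4, C5, C9, C10). The precursor is an open-chain 2-methyl-3-oxo ester tethered through a C5=C10 alkene and C6 to the bicyclic enone. The forward step must choose the alkene face from C6, close ring A through a chair with the ester axial, and close ring B trans to ring A.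

28 from 24 and 26: the C3–C4 bond is cut (C-acylation of a methylmalonate half ester). The conditions must be mild enough for the enone and the allylic, ester-activated C6–H.

24 from 23 from 21 and 7: the C1–C2 bond is cut with allylic transposition. The sigmatropic step converts an aldol carbinol at C5 into the C5=C10 alkene of defined geometry and adds C2 and C3. The demand is a chair transition state with the C6 substituent equatorial.

21 from 20 from 15 and 18: the C5–C6 bond is cut (aldol). A chiral auxiliary on C7 fixes C6, because the bridgehead C8, whose three ring arms are alike, cannot be relied on to direct an enolate face. The C5 centre is disposable.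

18 from 17 from 16, and 26 from 25: functional-group changes on small achiral pieces.

15 from 13 from 12 from 11 from 10: the C13–C16 bond of ring D is cut (alkyne carbocyclization of a silyl enol ether). The ketone can enolize only toward C13, so ring D closes without regiochemical doubt, and the bridge fixes C13 once C8 is set.

10 from 9 from 6 and 7: the C12 oxygen is removed (allylic oxidation), then the C6–C8 bond is cut with transposition. The quaternary C8 is thus taken back to a secondary allylic carbinol, whose configuration is relayed suprafacially. An entry by para C-propargylation of a phenol was set aside: unhindered phenoxides alkylate at oxygen and ortho carbon, and the later choice between enantiotopic enone halves would rest on telling two CH2–π groups apart.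

6 from 5 from 1 and 2: the C8–C15 bond is cut (propargyl addition to a vinylogous ester), followed by asymmetric carbonyl reduction.

## Other disconnections considered

Alternative 1: The cut is C9–C11 of ring C (with loss of water), leading back to an achiral 2-propargyl-2-(3-oxobutyl)cyclopentane-1,3-dione. The forward step is the Hajos–Parrish aldol: (S)-proline forms the enamine of the methyl ketone, C11 attacks one of the two enantiotopic ring carbonyls, and dehydration gives the enedione A1 with C8 fixed. In its favour: it is catalytic, metal-free and cheap, and it sets the quaternary C8 with the propargyl arm for ring D in a single operation. Against it here: A1 contains only rings B and C. C6 is a ketone carbon and lacks C7, so a one-carbon homologation with control of C6 is still needed. C10 is an unactivated ring methylene that would have to become a quaternary centre bearing ring A and C20. Enantioselectivity in this aldol usually drops when the angular group is larger than methyl. Comparison: for fixing C8 alone the alternative is the better (one step, against reduction plus rearrangement, steps 2 and 3, in the chosen plan). On structure it leaves eight stereocentres and two rings unaddressed, whereas step 17 of the chosen plan closes two rings and sets four stereocentres on a precursor that already holds C7, C19 and C20. Overall the chosen plan should be shorter.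

Alternative 2: The cut is C13–C16 of ring D, leading back to a 12,13-epoxide of a rings A–B–C tricycle with a propargyl group on C8. In the forward step Cp2TiCl (trivalent titanium) opens the epoxide homolytically, the C13 radical adds 5-exo-dig to the alkyne, and the vinyl radical is reduced to give A2. In its favour: one mild step gives ring D, the exocyclic methylene and a 12-hydroxyl already on the face of C20, ready to lactonize. The acid-sensitive alkene would appear only at the end. Against it: C12 and C13 are both secondary, so nothing directs C–O homolysis to C13. The epoxide would have to sit on the ring C face syn to the C10 substituent, the hindered one. The whole C4–C5–C10–C9 problem stays unsolved upstream. Comparison: mechanistically the two plans are equals (radical 5-exo closure with reductive termination). The alternative is better in setting the C12 configuration and ring D together and in delaying the exocyclic alkene; the chosen plan needs the separate face-selective reduction of step 18. The chosen plan is better in regiocontrol (ring D from an enol ether that can form in one direction only) and in step count, because the alternative's precursor needs a full A–B–C synthesis first.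

Alternative 3: The cut is C8–C9 and C13–C14, leading back to a ring A cyclohexane that carries a 2-silyloxydiene on C10 and an alpha-propargyl enone on C5. In the forward step an intramolecular Diels–Alder reaction (heat or Me2AlCl) closes ring B as a cyclopentanone and ring C as a silyl enol ether, giving A3. In its favour: two rings and two bonds form in one concerted, suprafacial step that sets the quaternary C8 and C9. Diene and dienophile are polarity-matched, the tether fixes the regiochemistry, and no radical can be reduced or oxidized prematurely. Against it: the precursor already needs a fully substituted ring A (C2 to C5 plus quaternary C10). C5 is alpha to the ketone and can epimerize. The face and endo/exo selectivity across a quaternary C10 is open. A3 has a ketone at C6 and no C7. Its enol ether points to C11, whereas closure of ring D needs the enolate toward C13. Me2AlCl could strip the acetal or the enol ether. Comparison: on bonds and rings formed in the key step the two plans are equal, and the alternative is better in building C8 stereospecifically within that step. The chosen plan sets more stereocentres (four against two), carries C7 from the start, and avoids a long linear construction of ring A before the key step.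

Key step: step 17

Remarks. Locants C1–C20 follow the gibberellane skeleton throughout. β means the face of the A/B system carrying H-5, H-9 and C-7; α means the face carrying C-19, C-20 and H-6. The C20 oxygen is carried as a tert-butyldimethylsilyl ether (no weak C–H bond near the chain-ending radical) and C7 and C19 as 2-(trimethylsilyl)ethyl esters; the carbon skeletons of precursor 28 and product 29 are unchanged by this. The stereodescriptors of 28 and 29 were checked centre by centre against 38 (C4, C5, C6, C8, C9, C10, C13 agree), so no structural correction was needed.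

## Steps

Step 1
Reactants: 1 3-ethoxycyclohex-2-en-1-one; 2 3-bromoprop-1-yne (propargyl bromide)
Product: 5 3-(prop-2-yn-1-yl)cyclohex-2-en-1-one, via allenylmagnesium bromide 3 (not isolated), via 3-ethoxy-1-(prop-2-yn-1-yl)cyclohex-2-en-1-ol 4 (not isolated)
Conditions: 2, Mg, HgCl2 (cat.), Et2O, 0 °C; add 1, THF, −20 °C → rt; 1 M HCl, 0 °C, 15 min
Reagents that add atoms: water, O
Why: The Grignard reagent from 2 reacts as allenylmagnesium bromide and transfers the propargyl group by SE2′ 1,2-addition to the vinylogous ester carbonyl; cold dilute acid then ionizes the tertiary alcohol and hydrolyzes the enol ether (Stork–Danheiser transposition). Brief, cold acid keeps the skipped enyne from moving into conjugation.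

Step 2
Reactants: 5 3-(prop-2-yn-1-yl)cyclohex-2-en-1-one
Product: 6 (1R)-3-(prop-2-yn-1-yl)cyclohex-2-en-1-ol
Conditions: (S)-2-methyl-CBS-oxazaborolidine (20 mol %), catecholborane (1.5 equiv), toluene, −78 °C; MeOH, then 1 M NaOH wash
Reagents that add atoms: none
Why: Corey–Bakshi–Shibata reduction: the oxazaborolidine binds the carbonyl with the alkenyl arm as the large group and hydride is delivered to one face, which should give the (R)-carbinol; catecholborane at −78 °C leaves the terminal alkyne alone. Any shortfall in enantiopurity can be removed at 15 or 20, where the minor antipode is a separable diastereomer.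

Step 3
Reactants: 6 (1R)-3-(prop-2-yn-1-yl)cyclohex-2-en-1-ol; 7 trimethyl orthoacetate
Product: 9 methyl 2-[(1S)-1-(prop-2-yn-1-yl)cyclohex-2-en-1-yl]acetate, via 1-methoxyethenyl ether of 6 8 (not isolated)
Conditions: 7 (6 equiv), EtCO2H (10 mol %), xylenes, 135 °C, MeOH distilled off
Reagents that add atoms: none
Why: Johnson–Claisen rearrangement: ketene acetal 8 rearranges suprafacially, so the C6–C8 bond forms on the ring face that carried the C–O bond and the carbinol configuration is relayed to the quaternary C8 ((1R)-alcohol to (1S)-ester). The ring alkene is left at C9=C11, where the enone is needed.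

Step 4
Reactants: 9 methyl 2-[(1S)-1-(prop-2-yn-1-yl)cyclohex-2-en-1-yl]acetate
Product: 10 methyl 2-[(1S)-4-oxo-1-(prop-2-yn-1-yl)cyclohex-2-en-1-yl]acetate
Conditions: Rh2(cap)4 (dirhodium tetrakis(caprolactamate), 1 mol %), t-BuOOH (70% aq., 5 equiv), K2CO3 (0.5 equiv), CH2Cl2, rt
Reagents that add atoms: tert-butyl hydroperoxide, CC(C)(C)OO
Why: Allylic C–H oxidation by a tert-butylperoxyl radical chain at C12, the only allylic methylene (the other allylic position is quaternary C8), should give one enone. The neopentyl propargylic CH2 of the terminal alkyne is expected to react much more slowly.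

Step 5
Reactants: 10 methyl 2-[(1S)-4-oxo-1-(prop-2-yn-1-yl)cyclohex-2-en-1-yl]acetate
Product: 11 methyl 2-[(1S)-4-[(tert-butyldimethylsilyl)oxy]-1-(prop-2-yn-1-yl)cyclohexa-2,4-dien-1-yl]acetate
Conditions: t-BuMe2SiOTf (1.3 equiv), Et3N (2 equiv), CH2Cl2, 0 °C; filtration through basic alumina
Reagents that add atoms: tert-butyldimethylsilyl trifluoromethanesulfonate, CC(C)(C)[Si](C)(C)OS(=O)(=O)C(F)(F)F
Why: Soft enolization: the ketone can enolize only toward C13 (C11 is vinylic, C8 quaternary), giving the cross-conjugated 2-silyloxydiene; the ester is not silylated under these conditions.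

Step 6
Reactants: 11 methyl 2-[(1S)-4-[(tert-butyldimethylsilyl)oxy]-1-(prop-2-yn-1-yl)cyclohexa-2,4-dien-1-yl]acetate
Product: 12 methyl 2-[(1S,5R)-6-methylidene-4-oxobicyclo[3.2.1]oct-2-en-1-yl]acetate
Conditions: AuCl(PPh3) (5 mol %), AgBF4 (5 mol %), toluene–MeOH (10:1), rt
Reagents that add atoms: none
Why: Conia-ene-type carbocyclization of a silyl enol ether: monovalent gold activates the alkyne, C13 attacks the internal alkyne carbon 5-exo-dig to form C13–C16, and protodeauration by methanol leaves the exocyclic methylene while methanol takes the silyl group. The bridge can span only one face, so C13 follows from C8 and a single bicyclo[3.2.1]octenone should form.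

Step 7
Reactants: 12 methyl 2-[(1S,5R)-6-methylidene-4-oxobicyclo[3.2.1]oct-2-en-1-yl]acetate
Product: 13 2-[(1S,5R)-6-methylidene-4-oxobicyclo[3.2.1]oct-2-en-1-yl]acetic acid
Conditions: LiOH·H2O (2 equiv), THF–H2O (3:1), 0 °C → rt; 1 M HCl to pH 3, 0 °C, immediate extraction
Reagents that add atoms: lithium hydroxide, [Li+].[OH-]
Why: Saponification of an unhindered methyl ester; the enone has no enolizable position (bridgehead C13, vinylic C11) and should survive. Cold, brief acidification keeps the acid from adding to the enone.

Step 8
Reactants: 13 2-[(1S,5R)-6-methylidene-4-oxobicyclo[3.2.1]oct-2-en-1-yl]acetic acid; 14 (4R)-4-benzyl-1,3-thiazolidine-2-thione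
Product: 15 1-[(4R)-4-benzyl-2-sulfanylidene-1,3-thiazolidin-3-yl]-2-[(1S,5R)-6-methylidene-4-oxobicyclo[3.2.1]oct-2-en-1-yl]ethan-1-one
Conditions: 14 (1.1 equiv), EDC·HCl (1.3 equiv), DMAP (0.2 equiv), CH2Cl2, 0 °C → rt
Reagents that add atoms: none
Why: Carbodiimide-mediated N-acylation installs the auxiliary under neutral conditions that do not touch the enone.

Step 9
Reactants: 16 2-methylidenepropane-1,3-diol
Product: 17 2-({[tert-butyl(dimethyl)silyl]oxy}methyl)prop-2-en-1-ol
Conditions: NaH (1.0 equiv), THF, 0 °C → rt; t-BuMe2SiCl (1.0 equiv)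
Reagents that add atoms: tert-butyldimethylsilyl chloride, CC(C)(C)[Si](C)(C)Cl
Why: Monosilylation of a symmetrical diol through its sparingly soluble monosodium alkoxide, which favours the mono ether.

Step 10
Reactants: 17 2-({[tert-butyl(dimethyl)silyl]oxy}methyl)prop-2-en-1-ol
Product: 18 2-({[tert-butyl(dimethyl)silyl]oxy}methyl)prop-2-enal
Conditions: MnO2 (activated, 15 equiv), CH2Cl2, rt; used at once
Reagents that add atoms: none
Why: MnO2 oxidizes the allylic alcohol selectively to the 2-substituted acrolein, which is used fresh because it polymerizes.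

Step 11
Reactants: 15 1-[(4R)-4-benzyl-2-sulfanylidene-1,3-thiazolidin-3-yl]-2-[(1S,5R)-6-methylidene-4-oxobicyclo[3.2.1]oct-2-en-1-yl]ethan-1-one; 18 2-({[tert-butyl(dimethyl)silyl]oxy}methyl)prop-2-enal
Product: 20 (2R,3R)-1-[(4R)-4-benzyl-2-sulfanylidene-1,3-thiazolidin-3-yl]-4-({[tert-butyl(dimethyl)silyl]oxy}methyl)-3-hydroxy-2-[(1R,5R)-6-methylidene-4-oxobicyclo[3.2.1]oct-2-en-1-yl]pent-4-en-1-one, via trichlorotitanium (Z)-enolate of 15 19 (not isolated)
Conditions: TiCl4 (1.05 equiv), i-Pr2NEt (1.1 equiv), N-methyl-2-pyrrolidinone (1.0 equiv), CH2Cl2, 0 °C; 18 (1.5 equiv), −78 → 0 °C; aq. NH4Cl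
Reagents that add atoms: none
Why: Titanium-mediated aldol of an N-acyl thiazolidinethione (Evans syn sense): soft enolization gives the (Z)-chlorotitanium enolate 19 (the enone cannot enolize), and with the amide additive the non-chelated Zimmerman–Traxler chair brings the aldehyde to the enolate face away from the benzyl group. This should set C6 as (R) under reagent control and so fix C6 relative to C8; the C5 carbinol centre is consumed in step 13.

Step 12
Reactants: 20 (2R,3R)-1-[(4R)-4-benzyl-2-sulfanylidene-1,3-thiazolidin-3-yl]-4-({[tert-butyl(dimethyl)silyl]oxy}methyl)-3-hydroxy-2-[(1R,5R)-6-methylidene-4-oxobicyclo[3.2.1]oct-2-en-1-yl]pent-4-en-1-one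
Product: 21 2-(trimethylsilyl)ethyl (2R,3R)-4-({[tert-butyl(dimethyl)silyl]oxy}methyl)-3-hydroxy-2-[(1R,5R)-6-methylidene-4-oxobicyclo[3.2.1]oct-2-en-1-yl]pent-4-enoate
Conditions: Me3SiCH2CH2OH (10 equiv), imidazole (3 equiv), DMAP (0.2 equiv), CH2Cl2, rt → 35 °C
Reagents that add atoms: 2-(trimethylsilyl)ethanol, C[Si](C)(C)CCO
Why: Alcoholysis of the activated N-acyl thiazolidinethione releases the auxiliary without a base strong enough for retro-aldol or epimerization at C6. The silylethyl ester is chosen because it is later cleaved by fluoride at silicon, whatever the hindrance at the carbonyl.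

Step 13
Reactants: 21 2-(trimethylsilyl)ethyl (2R,3R)-4-({[tert-butyl(dimethyl)silyl]oxy}methyl)-3-hydroxy-2-[(1R,5R)-6-methylidene-4-oxobicyclo[3.2.1]oct-2-en-1-yl]pent-4-enoate; 7 trimethyl orthoacetate
Product: 23 7-methyl 1-[2-(trimethylsilyl)ethyl] (2S,3Z)-4-({[tert-butyl(dimethyl)silyl]oxy}methyl)-2-[(1R,5R)-6-methylidene-4-oxobicyclo[3.2.1]oct-2-en-1-yl]hept-3-enedioate, via 1-methoxyethenyl ether of 21 22 (not isolated)
Conditions: 7 (8 equiv), EtCO2H (10 mol %), xylenes, 130 °C, MeOH distilled off
Reagents that add atoms: none
Why: Johnson–Claisen rearrangement of a 2-substituted secondary allylic alcohol: in the chair transition state the bulky C6 substituent is equatorial, so the trisubstituted C5=C10 alkene should form with C6 trans to the new C1–C2 chain (the Z isomer by priority), which is the geometry the cyclization needs. C1–C2 is formed, the C5 carbinol centre disappears and C6 is untouched.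

Step 14
Reactants: 23 7-methyl 1-[2-(trimethylsilyl)ethyl] (2S,3Z)-4-({[tert-butyl(dimethyl)silyl]oxy}methyl)-2-[(1R,5R)-6-methylidene-4-oxobicyclo[3.2.1]oct-2-en-1-yl]hept-3-enedioate
Product: 24 (4Z,6S)-4-({[tert-butyl(dimethyl)silyl]oxy}methyl)-6-[(1R,5R)-6-methylidene-4-oxobicyclo[3.2.1]oct-2-en-1-yl]-7-oxo-7-[2-(trimethylsilyl)ethoxy]hept-4-enoic acid
Conditions: Me3SnOH (4 equiv), ClCH2CH2Cl, 70 °C; 1 M HCl wash
Reagents that add atoms: trimethyltin hydroxide, C[Sn](C)(C)O
Why: Me3SnOH cleaves the unhindered methyl ester under near-neutral conditions; the alpha-branched silylethyl ester at C7 and the base-sensitive allylic C6–H should be left alone.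

Step 15
Reactants: 25 2,2,5-trimethyl-1,3-dioxane-4,6-dione
Product: 26 2-methyl-3-oxo-3-[2-(trimethylsilyl)ethoxy]propanoic acid
Conditions: Me3SiCH2CH2OH (1.2 equiv), toluene, 100 °C
Reagents that add atoms: 2-(trimethylsilyl)ethanol, C[Si](C)(C)CCO
Why: Thermal alcoholysis of the Meldrum's acid derivative (addition, then fragmentation with loss of acetone) gives the malonic half ester.

Step 16
Reactants: 24 (4Z,6S)-4-({[tert-butyl(dimethyl)silyl]oxy}methyl)-6-[(1R,5R)-6-methylidene-4-oxobicyclo[3.2.1]oct-2-en-1-yl]-7-oxo-7-[2-(trimethylsilyl)ethoxy]hept-4-enoic acid; 26 2-methyl-3-oxo-3-[2-(trimethylsilyl)ethoxy]propanoic acid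
Product: 28 bis[2-(trimethylsilyl)ethyl] (2S,3Z)-4-({[tert-butyl(dimethyl)silyl]oxy}methyl)-8-methyl-2-[(1R,5R)-6-methylidene-4-oxobicyclo[3.2.1]oct-2-en-1-yl]-7-oxonon-3-enedioate, via imidazolide of 24 27 (not isolated)
Conditions: 1,1′-carbonyldiimidazole (1.2 equiv), THF, rt; then 26 (2 equiv), MgCl2 (2 equiv), Et3N (4 equiv), THF–MeCN, rt → 40 °C; 10% citric acid
Reagents that add atoms: none
Why: Masamune–Brooks homologation: imidazolide 27 C-acylates the magnesium chelate of half ester 26 and the adduct loses CO2 on mild acid work-up, forming C3–C4 and the 2-methyl-3-oxo ester under conditions mild enough for the enone and for C6. C4 arises as both epimers, which does not matter because C4 becomes a radical.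

Step 17
Reactants: 28 bis[2-(trimethylsilyl)ethyl] (2S,3Z)-4-({[tert-butyl(dimethyl)silyl]oxy}methyl)-8-methyl-2-[(1R,5R)-6-methylidene-4-oxobicyclo[3.2.1]oct-2-en-1-yl]-7-oxonon-3-enedioate
Product: 29 bis[2-(trimethylsilyl)ethyl] 20-{[tert-butyl(dimethyl)silyl]oxy}-3,12-dioxogibberell-16-ene-7,19-dioate
Conditions: Mn(OAc)3·2H2O (2.5 equiv), degassed EtOH–AcOH (9:1), 0.02 M, 40 °C, argon
Reagents that add atoms: none
Why: Mn(OAc)3 (trivalent manganese) forms the manganese enolate of the keto ester and oxidizes it by inner-sphere electron transfer to the electrophilic C4 radical. This radical adds 6-endo to C5, the less substituted end of the electron-rich C5=C10 alkene, through a chair with the ester axial and the C6 chain (trans to C1 in the alkene) equatorial, which closes ring A and sets C4 (ester cis to C20) and C5. The alkene face is chosen by C6: allylic 1,3-strain against C20 holds H-6 in the alkene plane and the radical enters anti to the quaternary C8, which should give the required trans relation of H-5 and H-6. The tertiary, nucleophilic C10 radical then closes ring B 5-exo onto C9, the beta carbon of the enone, a polarity-matched step; the three-atom link C5–C6–C8 allows only a cis B/C junction, so C9 is attacked on the ring C face opposite the C15–C16 bridge. C10 should bond through the lobe that leaves C20 axial and the A/B junction trans; this is the selectivity the step needs most and the one the substrate secures least. The C11 alpha-keto radical abstracts hydrogen from ethanol and the 1-hydroxyethyl radical consumes the second equivalent of oxidant; Cu(OAc)2 is left out because it would oxidize the tertiary C10 radical. The closest known reaction type is the Mn(OAc)3-mediated 6-endo then 5-exo tandem cyclization of unsaturated 2-alkyl-3-oxo esters to trans-fused bicyclic keto esters with an axial ester. The exocyclic methylene cannot be reached by either radical in a favourable ring size, and the silyl ether on C20 offers no weak C–H bond for internal hydrogen transfer to the C11 radical.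

Step 18
Reactants: 29 bis[2-(trimethylsilyl)ethyl] 20-{[tert-butyl(dimethyl)silyl]oxy}-3,12-dioxogibberell-16-ene-7,19-dioate
Product: 30 bis[2-(trimethylsilyl)ethyl] 20-{[tert-butyl(dimethyl)silyl]oxy}-3α,12α-dihydroxygibberell-16-ene-7,19-dioate
Conditions: NaBH4 (4 equiv), CeCl3·7H2O (1 equiv), MeOH–THF (1:1), −40 → 0 °C
Reagents that add atoms: none
Why: Luche-type reduction of both ketones. At C12 the face syn to C10 is closed by the axial quaternary C10 and its CH2OSi arm, so hydride should come from the side of the C15–C16 bridge and place the hydroxyl on the α face, syn to C20. At C3 axial attack should give mainly the equatorial 3α-alcohol, whose configuration is of no consequence because C3 is re-oxidized in step 20.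

Step 19
Reactants: 30 bis[2-(trimethylsilyl)ethyl] 20-{[tert-butyl(dimethyl)silyl]oxy}-3α,12α-dihydroxygibberell-16-ene-7,19-dioate
Product: 31 bis[2-(trimethylsilyl)ethyl] 3α,12α,20-trihydroxygibberell-16-ene-7,19-dioate
Conditions: HF·pyridine, pyridine, THF, 0 °C → rt; pH 7 work-up
Reagents that add atoms: none
Why: Buffered HF·pyridine cleaves the primary silyl ether, while silylethyl esters need basic fluoride and stay. The triol is taken on without delay because the C20 hydroxyl lies 1,3-diaxial to the C19 ester.

Step 20
Reactants: 31 bis[2-(trimethylsilyl)ethyl] 3α,12α,20-trihydroxygibberell-16-ene-7,19-dioate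
Product: 34 bis[2-(trimethylsilyl)ethyl] 3-oxogibberell-16-ene-7,19,20-trioate 20,12α-lactone, via C20 lactol 32 (not isolated), via 3α-hydroxy 20,12α-lactone 33 (not isolated)
Conditions: PhI(OAc)2 (2.6 equiv), TEMPO (0.2 equiv), CH2Cl2, rt; then Dess–Martin periodinane (1.5 equiv), NaHCO3, rt
Reagents that add atoms: none
Why: Nitroxyl-catalysed oxidation is selective for the primary C20 alcohol; the aldehyde is captured by the 12α-hydroxyl as the six-membered lactol 32, which is oxidized on to lactone 33. Dess–Martin periodinane, added to the same flask once the diol is consumed, converts the remaining C3 alcohol to the ketone and completes any lactol oxidation.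

Step 21
Reactants: 34 bis[2-(trimethylsilyl)ethyl] 3-oxogibberell-16-ene-7,19,20-trioate 20,12α-lactone
Product: 36 bis[2-(trimethylsilyl)ethyl] 2β-hydroxy-3-oxogibberell-16-ene-7,19,20-trioate 20,12α-lactone, via potassium enolate of 34 35 (not isolated)
Conditions: KN(SiMe3)2 (1.15 equiv), THF, −78 °C; 3-phenyl-2-(phenylsulfonyl)oxaziridine (1.3 equiv), −78 °C; aq. NH4Cl
Reagents that add atoms: 3-phenyl-2-(phenylsulfonyl)oxaziridine, O=S(=O)(c1ccccc1)N1OC1c1ccccc1
Why: Only the C3 ketone now has an enolizable alpha position (C12 is no longer a carbonyl, the lactone has no alpha hydrogen, and the C6–H of the hindered ester is far less acidic), so enolate 35 forms at C2. The N-sulfonyloxaziridine should transfer oxygen to the β face because the α face is screened by the axial C19 ester and the axial C10–C20 bond, giving the equatorial 2β-hydroxy ketone.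

Step 22
Reactants: 36 bis[2-(trimethylsilyl)ethyl] 2β-hydroxy-3-oxogibberell-16-ene-7,19,20-trioate 20,12α-lactone
Product: 37 bis[2-(trimethylsilyl)ethyl] 2β,3β-dihydroxygibberell-16-ene-7,19,20-trioate 20,12α-lactone
Conditions: LiBH(s-Bu)3 (L-Selectride, 3.5 equiv), THF, −78 °C; AcOH quench at −78 °C
Reagents that add atoms: none
Why: The bulky trialkylborohydride should attack C3 along the equatorial trajectory (the axial path meets the 1,3-diaxial hydrogens on C1 and C5), giving the axial 3β-alcohol cis to the equatorial 2β-oxygen. The hindered lactone and the silylethyl esters are expected to be inert at −78 °C.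

Step 23
Reactants: 37 bis[2-(trimethylsilyl)ethyl] 2β,3β-dihydroxygibberell-16-ene-7,19,20-trioate 20,12α-lactone
Product: 38 2β,3β-dihydroxygibberell-16-ene-7,19,20-trioic acid 20,12α-lactone (CNP0212122.1)
Conditions: Bu4NF (6 equiv), THF, rt → 40 °C; 1 M HCl to pH 3, 0 °C
Reagents that add atoms: none
Why: Fluoride attacks silicon and both 2-(trimethylsilyl)ethyl esters fragment to carboxylate, ethene and Me3SiF, so even the hindered axial C19 ester is freed without hydroxide. Lactone, diol, C6 and the exocyclic alkene should be untouched, and acidification gives the diacid lactone.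

## Compound list

1 | 3-ethoxycyclohex-2-en-1-one | CCOC1=CC(=O)CCC1 | starting material
2 | 3-bromoprop-1-yne (propargyl bromide) | C#CCBr | starting material
3 | allenylmagnesium bromide | C=C=C[Mg]Br | intermediate
4 | 3-ethoxy-1-(prop-2-yn-1-yl)cyclohex-2-en-1-ol (racemic) | CCOC1=CC(O)(CC#C)CCC1 | intermediate
5 | 3-(prop-2-yn-1-yl)cyclohex-2-en-1-one | O=C1C=C(CC#C)CCC1 | intermediate
6 | (1R)-3-(prop-2-yn-1-yl)cyclohex-2-en-1-ol | O[C@H]1C=C(CC#C)CCC1 | intermediate
7 | trimethyl orthoacetate | CC(OC)(OC)OC | starting material
8 | (1R)-1-[(1-methoxyethenyl)oxy]-3-(prop-2-yn-1-yl)cyclohex-2-ene | COC(=C)O[C@H]1C=C(CC#C)CCC1 | intermediate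
9 | methyl 2-[(1S)-1-(prop-2-yn-1-yl)cyclohex-2-en-1-yl]acetate | COC(=O)C[C@@]1(CC#C)CCCC=C1 | intermediate
10 | methyl 2-[(1S)-4-oxo-1-(prop-2-yn-1-yl)cyclohex-2-en-1-yl]acetate | COC(=O)C[C@@]1(CC#C)CCC(=O)C=C1 | intermediate
11 | methyl 2-[(1S)-4-[(tert-butyldimethylsilyl)oxy]-1-(prop-2-yn-1-yl)cyclohexa-2,4-dien-1-yl]acetate | COC(=O)C[C@@]1(CC#C)CC=C(O[Si](C)(C)C(C)(C)C)C=C1 | intermediate
12 | methyl 2-[(1S,5R)-6-methylidene-4-oxobicyclo[3.2.1]oct-2-en-1-yl]acetate | COC(=O)C[C@@]12CC(=C)[C@@H](C1)C(=O)C=C2 | intermediate
13 | 2-[(1S,5R)-6-methylidene-4-oxobicyclo[3.2.1]oct-2-en-1-yl]acetic acid | OC(=O)C[C@@]12CC(=C)[C@@H](C1)C(=O)C=C2 | intermediate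
14 | (4R)-4-benzyl-1,3-thiazolidine-2-thione | S=C1N[C@H](Cc2ccccc2)CS1 | starting material
15 | 1-[(4R)-4-benzyl-2-sulfanylidene-1,3-thiazolidin-3-yl]-2-[(1S,5R)-6-methylidene-4-oxobicyclo[3.2.1]oct-2-en-1-yl]ethan-1-one | S=C1SC[C@@H](Cc2ccccc2)N1C(=O)C[C@@]34CC(=C)[C@@H](C3)C(=O)C=C4 | intermediate
16 | 2-methylidenepropane-1,3-diol | C=C(CO)CO | starting material
17 | 2-({[tert-butyl(dimethyl)silyl]oxy}methyl)prop-2-en-1-ol | C=C(CO)CO[Si](C)(C)C(C)(C)C | intermediate
18 | 2-({[tert-butyl(dimethyl)silyl]oxy}methyl)prop-2-enal | C=C(C=O)CO[Si](C)(C)C(C)(C)C | intermediate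
19 | trichlorotitanium (Z)-enolate of 15 | Cl[Ti](Cl)(Cl)O/C(=C\[C@@]34CC(=C)[C@@H](C3)C(=O)C=C4)N1C(=S)SC[C@H]1Cc2ccccc2 | intermediate
20 | (2R,3R)-1-[(4R)-4-benzyl-2-sulfanylidene-1,3-thiazolidin-3-yl]-4-({[tert-butyl(dimethyl)silyl]oxy}methyl)-3-hydroxy-2-[(1R,5R)-6-methylidene-4-oxobicyclo[3.2.1]oct-2-en-1-yl]pent-4-en-1-one (syn aldol; C6 R, C5 R) | S=C1SC[C@@H](Cc2ccccc2)N1C(=O)[C@@H]([C@@H](O)C(=C)CO[Si](C)(C)C(C)(C)C)[C@@]34CC(=C)[C@@H](C3)C(=O)C=C4 | intermediate
21 | 2-(trimethylsilyl)ethyl (2R,3R)-4-({[tert-butyl(dimethyl)silyl]oxy}methyl)-3-hydroxy-2-[(1R,5R)-6-methylidene-4-oxobicyclo[3.2.1]oct-2-en-1-yl]pent-4-enoate | C[Si](C)(C)CCOC(=O)[C@@H]([C@@H](O)C(=C)CO[Si](C)(C)C(C)(C)C)[C@@]12CC(=C)[C@@H](C1)C(=O)C=C2 | intermediate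
22 | 1-methoxyethenyl ether of 21 (ketene acetal on O-5) | C[Si](C)(C)CCOC(=O)[C@@H]([C@@H](OC(=C)OC)C(=C)CO[Si](C)(C)C(C)(C)C)[C@@]12CC(=C)[C@@H](C1)C(=O)C=C2 | intermediate
23 | 7-methyl 1-[2-(trimethylsilyl)ethyl] (2S,3Z)-4-({[tert-butyl(dimethyl)silyl]oxy}methyl)-2-[(1R,5R)-6-methylidene-4-oxobicyclo[3.2.1]oct-2-en-1-yl]hept-3-enedioate | COC(=O)CC/C(CO[Si](C)(C)C(C)(C)C)=C/[C@H](C(=O)OCC[Si](C)(C)C)[C@@]12CC(=C)[C@@H](C1)C(=O)C=C2 | intermediate
24 | (4Z,6S)-4-({[tert-butyl(dimethyl)silyl]oxy}methyl)-6-[(1R,5R)-6-methylidene-4-oxobicyclo[3.2.1]oct-2-en-1-yl]-7-oxo-7-[2-(trimethylsilyl)ethoxy]hept-4-enoic acid | OC(=O)CC/C(CO[Si](C)(C)C(C)(C)C)=C/[C@H](C(=O)OCC[Si](C)(C)C)[C@@]12CC(=C)[C@@H](C1)C(=O)C=C2 | intermediate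
25 | 2,2,5-trimethyl-1,3-dioxane-4,6-dione | CC1C(=O)OC(C)(C)OC1=O | starting material
26 | 2-methyl-3-oxo-3-[2-(trimethylsilyl)ethoxy]propanoic acid (racemic) | CC(C(=O)O)C(=O)OCC[Si](C)(C)C | intermediate
27 | imidazolide of 24 | O=C(CC/C(CO[Si](C)(C)C(C)(C)C)=C/[C@H](C(=O)OCC[Si](C)(C)C)[C@@]12CC(=C)[C@@H](C1)C(=O)C=C2)n1ccnc1 | intermediate
28 | bis[2-(trimethylsilyl)ethyl] (2S,3Z)-4-({[tert-butyl(dimethyl)silyl]oxy}methyl)-8-methyl-2-[(1R,5R)-6-methylidene-4-oxobicyclo[3.2.1]oct-2-en-1-yl]-7-oxonon-3-enedioate (both epimers at the methyl-bearing carbon, C4 of the gibberellane numbering) | C[Si](C)(C)CCOC(=O)C(C)C(=O)CC/C(CO[Si](C)(C)C(C)(C)C)=C/[C@H](C(=O)OCC[Si](C)(C)C)[C@@]12CC(=C)[C@@H](C1)C(=O)C=C2 | intermediate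
29 | bis[2-(trimethylsilyl)ethyl] 20-{[tert-butyl(dimethyl)silyl]oxy}-3,12-dioxogibberell-16-ene-7,19-dioate (A/B trans, B/C cis; H-5, H-9, C-7 β; C-19, C-20 α) | C=C1C[C@]23C[C@H]1C(=O)C[C@H]2[C@@]2(CCC(=O)[C@@](C)(C(=O)OCC[Si](C)(C)C)[C@H]2[C@@H]3C(=O)OCC[Si](C)(C)C)CO[Si](C)(C)C(C)(C)C | intermediate
30 | bis[2-(trimethylsilyl)ethyl] 20-{[tert-butyl(dimethyl)silyl]oxy}-3α,12α-dihydroxygibberell-16-ene-7,19-dioate | C=C1C[C@]23C[C@H]1[C@@H](O)C[C@H]2[C@@]2(CC[C@@H](O)[C@@](C)(C(=O)OCC[Si](C)(C)C)[C@H]2[C@@H]3C(=O)OCC[Si](C)(C)C)CO[Si](C)(C)C(C)(C)C | intermediate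
31 | bis[2-(trimethylsilyl)ethyl] 3α,12α,20-trihydroxygibberell-16-ene-7,19-dioate | C=C1C[C@]23C[C@H]1[C@@H](O)C[C@H]2[C@@]2(CC[C@@H](O)[C@@](C)(C(=O)OCC[Si](C)(C)C)[C@H]2[C@@H]3C(=O)OCC[Si](C)(C)C)CO | intermediate
32 | bis[2-(trimethylsilyl)ethyl] 12α,20-epoxy-3α,20-dihydroxygibberell-16-ene-7,19-dioate (lactol, both C20 epimers) | C=C1C[C@]23C[C@H]1[C@@H]1C[C@H]2[C@@]2(CC[C@@H](O)[C@@](C)(C(=O)OCC[Si](C)(C)C)[C@H]2[C@@H]3C(=O)OCC[Si](C)(C)C)C(O)O1 | intermediate
33 | bis[2-(trimethylsilyl)ethyl] 3α-hydroxygibberell-16-ene-7,19,20-trioate 20,12α-lactone | C=C1C[C@]23C[C@H]1[C@@H]1C[C@H]2[C@@]2(CC[C@@H](O)[C@@](C)(C(=O)OCC[Si](C)(C)C)[C@H]2[C@@H]3C(=O)OCC[Si](C)(C)C)C(=O)O1 | intermediate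
34 | bis[2-(trimethylsilyl)ethyl] 3-oxogibberell-16-ene-7,19,20-trioate 20,12α-lactone | C=C1C[C@]23C[C@H]1[C@@H]1C[C@H]2[C@@]2(CCC(=O)[C@@](C)(C(=O)OCC[Si](C)(C)C)[C@H]2[C@@H]3C(=O)OCC[Si](C)(C)C)C(=O)O1 | intermediate
35 | potassium 2-en-3-olate of 34 | C=C1C[C@]23C[C@H]1[C@@H]1C[C@H]2[C@@]2(CC=C([O-])[C@@](C)(C(=O)OCC[Si](C)(C)C)[C@H]2[C@@H]3C(=O)OCC[Si](C)(C)C)C(=O)O1.[K+] | intermediate
36 | bis[2-(trimethylsilyl)ethyl] 2β-hydroxy-3-oxogibberell-16-ene-7,19,20-trioate 20,12α-lactone | C=C1C[C@]23C[C@H]1[C@@H]1C[C@H]2[C@@]2(C[C@H](O)C(=O)[C@@](C)(C(=O)OCC[Si](C)(C)C)[C@H]2[C@@H]3C(=O)OCC[Si](C)(C)C)C(=O)O1 | intermediate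
37 | bis[2-(trimethylsilyl)ethyl] 2β,3β-dihydroxygibberell-16-ene-7,19,20-trioate 20,12α-lactone | C=C1C[C@]23C[C@H]1[C@@H]1C[C@H]2[C@@]2(C[C@H](O)[C@H](O)[C@@](C)(C(=O)OCC[Si](C)(C)C)[C@H]2[C@@H]3C(=O)OCC[Si](C)(C)C)C(=O)O1 | intermediate
38 | 2β,3β-dihydroxygibberell-16-ene-7,19,20-trioic acid 20,12α-lactone (CNP0212122.1) | C=C1C[C@]23C[C@H]1[C@@H]1C[C@H]2[C@@]2(C[C@H](O)[C@H](O)[C@@](C)(C(=O)O)[C@H]2[C@@H]3C(=O)O)C(=O)O1 | target

## Step count and least certain steps

Total: 23 steps. Longest linear sequence: 20 steps (steps 1–8, 11–14, 16–23, from 1 to 38); steps 9–10 and step 15 are side branches.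

Step 17 (key step). The likeliest failures are closure of ring B through the other lobe of the C10 radical, which would give the cis A/B isomer, and one-electron oxidation of the tertiary C10 radical by trivalent manganese before it cyclizes. Five-membered closures of cyclohexyl radicals often prefer a cis junction, and tertiary radicals are the ones Mn(OAc)3 oxidizes. The fallback replaces the oxidative cascade by a reductive radical chain. From 28, NBS with Mg(ClO4)2 (cat.) in MeCN should brominate the dicarbonyl carbon to give the 2-(trimethylsilyl)ethyl 2-bromo-2-methyl-3-oxo ester F1. Slow addition of Bu3SnH with Et3B/air initiation in toluene at −20 °C then generates the same C4 radical with no oxidant present, allows a lower temperature for the ring B closure, and ends the chain by hydrogen transfer from tin to C11. The route is rejoined at 29.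

Step 4. Hydrogen abstraction could occur at the propargylic methylene as well as at C12, or oxidation could run on past the enone, because the peroxyl radical chain is not very selective between activated C–H bonds. The fallback changes the mechanism to an ene reaction followed by a 2,3-shift. From 9, SeO2 (cat.) with t-BuOOH in CH2Cl2 should hydroxylate C12 to give methyl 2-[(1S)-4-hydroxy-1-(prop-2-yn-1-yl)cyclohex-2-en-1-yl]acetate F2, and Dess–Martin periodinane then gives 10, where the route is rejoined.

Step 13. At 130 °C with acid the C5 oxygen of 21 is allylic and beta to the C7 ester, so ionization and elimination to a conjugated diene ester could overtake the rearrangement. The fallback moves the sigmatropic step to low temperature under basic conditions. From 21, Ac2O and DMAP give the C5 acetate F3. LiN(i-Pr)2 added at −78 °C to F3 premixed with Me3SiCl and Et3N forms the silyl ketene acetal of the unhindered acetate, which rearranges on warming to rt (Ireland–Claisen). Acidic work-up gives acid 24 directly, so the route is rejoined at 24 and 23 is bypassed.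

Step 18. Hydride delivery to C12 from the face syn to C10 would give the 12β-alcohol, which cannot lactonize. The face that must be used is itself flanked by the C16 bridge carbon, so the preference is not certain. The fallback lets the ring fix the configuration. From 29, HF·pyridine frees the C20 alcohol, which closes onto the C12 ketone as the 12,20-hemiketal F4. PhI(OAc)2/TEMPO followed by NaClO2, NaH2PO4 and 2-methylbut-2-ene oxidizes C20 to the acid, which exists as the 12-hydroxy 20,12-lactone (pseudo acid) F5. Et3SiH with BF3·OEt2 in CH2Cl2 at −78 °C reduces the acyloxycarbenium ion, and hydride can only enter from the outer face of the bridged lactone. This gives 34, where the route is rejoined; 30 to 33 are bypassed and C3 is never reduced.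

Step 20. Before or during the oxidation the C19 acyl group could migrate onto the free C20 hydroxyl (closure to a 19,20-lactone), because the two groups are held 1,3-diaxial; oxidation of the 12-hydroxyl ahead of lactol formation is the second risk. The fallback is an oxidative desilylation that never lets the C20 alcohol build up. From 30, PhI(OAc)2, TEMPO (cat.) and Bi(OTf)3 (cat.) in wet MeCN unmask and oxidize the silyl ether in one operation, and Dess–Martin periodinane is then added as in the main route. This rejoins the route at 34; no new compound arises on this path (F0).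

## Further compounds

F1 | step 17 | bis[2-(trimethylsilyl)ethyl] (2S,3Z)-8-bromo-4-({[tert-butyl(dimethyl)silyl]oxy}methyl)-8-methyl-2-[(1R,5R)-6-methylidene-4-oxobicyclo[3.2.1]oct-2-en-1-yl]-7-oxonon-3-enedioate | C[Si](C)(C)CCOC(=O)C(C)(Br)C(=O)CC/C(CO[Si](C)(C)C(C)(C)C)=C/[C@H](C(=O)OCC[Si](C)(C)C)[C@@]12CC(=C)[C@@H](C1)C(=O)C=C2
F2 | step 4 | methyl 2-[(1S)-4-hydroxy-1-(prop-2-yn-1-yl)cyclohex-2-en-1-yl]acetate (both carbinol epimers) | COC(=O)C[C@@]1(CC#C)CCC(O)C=C1
F3 | step 13 | 2-(trimethylsilyl)ethyl (2R,3R)-3-acetoxy-4-({[tert-butyl(dimethyl)silyl]oxy}methyl)-2-[(1R,5R)-6-methylidene-4-oxobicyclo[3.2.1]oct-2-en-1-yl]pent-4-enoate | C[Si](C)(C)CCOC(=O)[C@@H]([C@@H](OC(C)=O)C(=C)CO[Si](C)(C)C(C)(C)C)[C@@]12CC(=C)[C@@H](C1)C(=O)C=C2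
F4 | step 18 | bis[2-(trimethylsilyl)ethyl] 12α,20-epoxy-12-hydroxy-3-oxogibberell-16-ene-7,19-dioate (12,20-hemiketal) | C=C1C[C@]23C[C@H]1[C@]1(O)C[C@H]2[C@@]2(CCC(=O)[C@@](C)(C(=O)OCC[Si](C)(C)C)[C@H]2[C@@H]3C(=O)OCC[Si](C)(C)C)CO1
F5 | step 18 | bis[2-(trimethylsilyl)ethyl] 12-hydroxy-3-oxogibberell-16-ene-7,19,20-trioate 20,12α-lactone (pseudo acid) | C=C1C[C@]23C[C@H]1[C@]1(O)C[C@H]2[C@@]2(CCC(=O)[C@@](C)(C(=O)OCC[Si](C)(C)C)[C@H]2[C@@H]3C(=O)OCC[Si](C)(C)C)C(=O)O1
F0 | step 20 | none | none
A1 | alternative 1 | (7aR)-7a-(prop-2-yn-1-yl)-2,3,7,7a-tetrahydro-1H-indene-1,5(6H)-dione (rings B and C, C6 and C12 ketones) | C#CC[C@]12CCC(=O)C=C1CCC2=O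
A2 | alternative 2 | trimethyl 12α-hydroxy-2β,3β-(isopropylidenedioxy)gibberell-16-ene-7,19,20-trioate | C=C1C[C@]23C[C@H]1[C@@H](O)C[C@H]2[C@@]2(C[C@H](O5)[C@H](OC5(C)C)[C@@](C)(C(=O)OC)[C@H]2[C@@H]3C(=O)OC)C(=O)OC
A3 | alternative 3 | rings A–B–C tricycle: dimethyl 19,20-diester with 2β,3β-isopropylidenedioxy group, C6 ketone, C11=C12 tert-butyldimethylsilyl enol ether and C8 prop-2-yn-1-yl group | C#CC[C@]23CCC(O[Si](C)(C)C(C)(C)C)=C[C@H]2[C@@]2(C[C@H](O5)[C@H](OC5(C)C)[C@@](C)(C(=O)OC)[C@H]2C3=O)C(=O)OC
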